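## Analysis of the target

The target contains a single carbocycle, a cyclohexane with four stereocentres (C1, C3, C4, C5); its only other rings are the two phenols of the side chains. C1 is quaternary, carries a hydroxyl and a carboxylic acid, and sits between the methylenes C2 and C6, while C3, C4 and C5 are contiguous carbinol carbons of which O3 is free and O4 and O5 carry (E)-4-hydroxycinnamoyl esters. The relative configuration is that of natural (−)-quinic acid: O1 is cis to O3, the carboxyl group is cis to O5, O3 is cis to O4, and O4 is trans to O5. The sensitive groups are the two conjugated esters (cleaved by base and nucleophiles, and prone to migrate from O4 to the neighbouring cis hydroxyl at C3), their alkenes (no hydrogenolysis, no late osmylation), the free phenols, and the α-hydroxy acid, which closes onto a free O5 once the carboxyl is activated. The synthesis is hard for two reasons: the 1,3,4,5-oxygenated ring must be made as one enantiomer, and three secondary hydroxyls of similar reactivity must be told apart so that only O4 and O5 are acylated and everything is unmasked at the end without base or reduction. The strategy rests on C1: a quaternary, oxygenated, carbonyl-bearing carbon flanked by two CH2 groups is what a 2-acyloxyacrolein delivers in a [4+2] cycloaddition with butadiene, and the alkene left at C4=C5 sits where the other oxygens are needed. Once C1 is fixed, its carboxyl can reach only one face of C5, and the resulting lactone bridge distinguishes the two faces of the ring and, later, O3 from O4.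

## Retrosynthetic reasoning

**Protecting groups (19 ⇐ 18 ⇐ 17).** The last two operations only remove protecting groups, and both are acidic. The aryl acetates of 18 are hydrolysed last; before that, the 4-methoxybenzyl ether on O3 and the 4-methoxybenzyl ester of 17 are cleaved by acidolysis. Acid is chosen because base would cleave and shift the cinnamoyl esters and hydrogenolysis would reduce their alkenes. The benzyl-type groups go first, while the phenols are still acetylated and their rings are poor nucleophiles for the benzyl cation.

**The two ester C–O bonds (17 ⇐ 14 + 16; 16 ⇐ 15).** The acyl groups are the most fragile part of the molecule, so the O4–acyl and O5–acyl bonds are cut next. Both are identical, so one operation with acid chloride 16 (from acid 15) installs them. The forward reaction needs a substrate in which only O4 and O5 can react. In triol 14, O3 is etherified, O1 is tertiary and unreactive, and the carboxyl is esterified so that it cannot relactonise onto O5.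

**Carboxyl ester and lactone (14 ⇐ 13 ⇐ 12).** The ester of 14 comes from acid 13 by carboxylate alkylation. Acid 13 comes from the bicyclic lactone 12 by a single saponification that opens the lactone (freeing O5 and the carboxyl) and removes the tertiary benzoate on O1. The benzoate is thus used as a protecting group for exactly as long as the lactone exists.

**The O3 ether (12 ⇐ 10 through 11).** The benzyl–O3 bond is cut at the lactone stage because only there do O3 and O4 differ strongly. In the bridged chair of 10, O3 is equatorial and O4 is axial, and O5 is tied up in the lactone. The stannylene acetal 11 of this cis-diol should alkylate at the equatorial oxygen.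

**C3–O and C4–O (10 ⇐ 9).** Both bonds are cut together to the alkene 9. The forward reaction is a syn-dihydroxylation that must take place on the face away from the lactone bridge, giving O3 and O4 cis to each other and trans to O5.

**Lactone C5–O bond and alkene position (9 ⇐ 8 ⇐ 7).** The C5–O bond is cut and the alkene is moved back from C3=C4 to C4=C5. Forward, halolactonisation of acid 7 delivers O5 on the face of the carboxyl group and places the halogen trans at C4; anti-elimination from 8 can then only run toward C3. Two stereocentres and the transposition are obtained from C1 alone.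

**Oxidation level (7 ⇐ 6).** The acid is traced back to the aldehyde 6, which is what the cycloaddition produces.

**Ring bonds C1–C6 and C2–C3 (6 ⇐ 4 + 5).** This is the only C–C disconnection of the route. Cutting here gives the symmetric diene 5, so no regiochemical or endo/exo question arises, and the enal 4, which already carries the C1 oxygen and the C1 carbonyl. The forward reaction must form the ring and the quaternary centre in one step and control a single element, the enantiotopic faces of 4.

**The dienophile (4 ⇐ 3 ⇐ 1 + 2).** Enal 4 is unmasked by a thermal retro-[4+2] fragmentation of the enol benzoate 3, made by O-benzoylation of ketone 1 with 2. These are two reliable steps, so the risk of the route sits in the cycloaddition.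

## Alternatives that were turned down

**Alternative 1:** The ring and the C3, C4 and C5 stereocentres would be taken from (−)-shikimic acid A1, and the bond cut is C1–O. A1 would be converted into allyl 4,5-bis-O-[(E)-4-acetoxycinnamoyl]shikimate A2. The key step is a hydroxyl-directed epoxidation of C1=C2 on the face of the free O3, giving the oxirane allyl 1,2-anhydro-4,5-bis-O-[(E)-4-acetoxycinnamoyl]-2-hydroxyquinate A3; the extra C2–O bond has to be removed afterwards.
- For it: six ring carbons and three of the four stereocentres come from the chiral pool, no asymmetric catalysis is needed, and the route is shorter on paper. On stereochemical security at C3–C5 and on step count it is stronger than the chosen route.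
- Against it: C1=C2 of A2 is conjugated with the ester and electron-poor, so electrophilic, hydroxyl-directed oxidants react slowly. The basic peroxide conditions that do epoxidise enoates are not hydroxyl-directed and would attack the four esters. The O4 acyl group sits beside a free cis hydroxyl throughout and can migrate. Making A2 requires the allylic O3, the most reactive hydroxyl of A1, to stay free while O4 and O5 are acylated. The C2–O bond of A3 must then be cut selectively at C2 in the presence of two cinnamate alkenes and four esters.
- What the chosen route offers instead: a C1 oxygen that is correct from the ring-forming step, no sacrificial oxygen, and acylation as the last constructive step with O3 blocked.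

**Alternative 2:** Both ester C–O bonds at C4 and C5 are cut at once, back to the pivalaldehyde dioxolanone of 3-O-(tert-butyldimethylsilyl)-4,5-didehydro-4,5-dideoxyquinic acid A4, a C4=C5 cyclohexene in which O3 is silylated and O1 and the carboxyl are tied in the dioxolanone. In the forward step I2 and two equivalents of silver (E)-4-acetoxycinnamate A5 add across the alkene under Prévost conditions: iodonium formation, anti opening by the carboxylate, closure to the acyloxonium ion and a second anti opening give the trans diester 4,5-bis-O-[(E)-4-acetoxycinnamoyl]-3-O-(tert-butyldimethylsilyl)quinic acid pivalaldehyde dioxolanone A6.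
- For it: it is the most direct way to the 4,5-diester. No diol, no separate acylation and no O3/O4 differentiation are needed, and the trans geometry follows from the mechanism. On directness of ester installation it is stronger than the chosen route.
- Against it: two trans diesters are possible (O4 down/O5 up, as needed, or the reverse). Which one forms depends on the face of iodonium formation and on which carbon of the acyloxonium ion is attacked. In A4 neither the allylic silyl ether nor the spiro-acetal gives a clear bias, and the required product A6 has O4 cis to the bulky O3 substituent. Two equivalents of A5, itself made from acid 15, are consumed. A4 still needs C3 set relative to C1, an allylic oxygenation of a cyclohexene like 6 with no obvious control element.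
- What the chosen route offers instead: every carbinol centre is set by an intramolecular or bicyclic constraint (lactonisation, anti-elimination, exo osmylation), so no step relies on an unbiased facial choice.

**Alternative 3:** The C3=C4 bond of the bicyclic alkene lactone is cut. (S)-Malic acid A7 would be elaborated to the cis-lactone (3S,5R)-3-allyl-3-hydroxy-5-vinyldihydrofuran-2(3H)-one A8, and the second-generation Grubbs catalyst (H2IMes)(PCy3)Cl2Ru=CHPh would close the carbocycle to (1S,5R)-1-hydroxy-6-oxabicyclo[3.2.1]oct-3-en-7-one A9. A9 is the debenzoylated counterpart of 9 and would continue through the same downstream chemistry.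
- For it: C1 comes from the chiral pool, so its configuration is not a question of enantioselectivity, and no pressurised, sluggish diene is involved. On these two points it is stronger than the chosen route.
- Against it: before ring closure a second stereocentre (C5) must be set cis to the C1 allyl group by open-chain diastereocontrol, which the iodolactonisation of the chosen route makes automatic. The metathesis must close a bridged ring across a γ-lactone with both alkenyl arms pseudo-axial, in competition with oligomerisation. Building A8 from A7 (acetalisation, α-allylation, chain adjustment, vinyl addition, lactonisation) takes clearly more steps than the six in which 9 is reached.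
- What the chosen route offers instead: the quaternary centre, the ring and the alkene in one catalytic step, with only one stereocentre controlled by an external agent.

Key step: step 3

**Assumptions.**
- Ring atoms carry quinic acid numbering throughout (C1 quaternary, C2 and C6 methylenes, C3–C5 oxygenated), also where the systematic name uses other locants; "quinic acid", "quinate" and "quinide" (the 1,5-lactone) mean the natural (−)-(1S,3R,4S,5R) series.
- The (S)-configured diammonium catalyst is taken to shield the Re face of C1 of the iminium ion; if the sense of induction is the opposite, the commercial (R)-antipode is used and nothing else changes.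

## Route

Step 1
Reactants: 1 2,2-dimethyl-1,3-dioxan-5-one; 2 benzoyl chloride
Product: 3 2,2-dimethyl-4H-1,3-dioxin-5-yl benzoate
Conditions: Et3N, DMAP (cat.), CH2Cl2, 0 °C to rt
Reagents that add atoms: none
Why: Enol ester formation by O-acylation of a ketone under soft enolisation: the α-hydrogens of 1 are acidified by the carbonyl and the adjacent ring oxygen, and the hard acylpyridinium electrophile is taken up at the enolate oxygen.

Step 2
Reactants: 3 2,2-dimethyl-4H-1,3-dioxin-5-yl benzoate
Product: 4 2-(benzoyloxy)prop-2-enal
Conditions: toluene, 110 °C, N2 stream, BHT (trace); used at once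
Reagents that add atoms: none
Why: Thermal retro-hetero-Diels–Alder ([4+2] cycloreversion) of the 4H-1,3-dioxin: the O1–C2 and O3–C4 bonds of the dioxin ring break, the acetal carbon leaves with O3 as acetone and is swept out, and the remaining O1=C6–C5=C4 oxadiene is the enal 4, which is used directly because it polymerises on storage.

Step 3
Reactants: 4 2-(benzoyloxy)prop-2-enal; 5 buta-1,3-diene
Product: 6 (S)-1-formylcyclohex-3-en-1-yl benzoate
Conditions: (S)-1,1'-binaphthyl-2,2'-diamine (10 mol %), HNTf2 (19 mol %), EtCN, 5 (excess), sealed vessel, −40 to −20 °C; aq. work-up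
Reagents that add atoms: none
Why: One NH2 group of the catalyst condenses with the aldehyde of 4 to a primary iminium ion, which lowers the LUMO of the C1=C2 π-bond far below that of the free enal, while the second ammonium group hydrogen-bonds to the benzoate carbonyl and holds the iminium in one rigid conformation. Butadiene in its s-cis form then adds across C1=C2 in a concerted, asynchronous [4+2] cycloaddition in which C2–C3 bonding runs ahead of C1–C6, and hydrolysis of the product iminium returns the catalyst. The closest known reaction type is the enantioselective Diels–Alder reaction of α-acyloxyacroleins with cyclic and 2-substituted acyclic dienes under chiral primary ammonium catalysis; unsubstituted butadiene is a less reactive member of the same diene class and is therefore used in excess in a closed vessel. The cyclohexene ring is closed by an intermolecular suprafacial–suprafacial cycloaddition that forms both ring bonds in one step, so no separate cyclisation mode arises. The only new stereocentre, C1, is set by the catalyst: one binaphthyl arm blocks the Re face of C1, the diene terminus bonds to the Si face, and this gives the S configuration. Endo/exo and regiochemical questions do not exist because 5 is unsubstituted and symmetric, so the step needs enantiofacial selectivity alone, which the hydrogen-bonded, ion-paired iminium in a nitrile solvent at low temperature is meant to secure. The uncatalysed reaction of free 4 is slow at these temperatures, which protects the enantiomeric purity.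

Step 4
Reactants: 6 (S)-1-formylcyclohex-3-en-1-yl benzoate
Product: 7 (S)-1-(benzoyloxy)cyclohex-3-ene-1-carboxylic acid
Conditions: NaClO2, NaH2PO4, 2-methylbut-2-ene, t-BuOH/H2O, 0 °C to rt
Reagents that add atoms: sodium chlorite, [Na+].[O-]Cl=O
Why: Pinnick oxidation: chlorous acid adds to the aldehyde and fragments to the acid, and 2-methylbut-2-ene scavenges HOCl so that the ring alkene is not chlorinated. C1 carries no hydrogen and cannot epimerise.

Step 5
Reactants: 7 (S)-1-(benzoyloxy)cyclohex-3-ene-1-carboxylic acid
Product: 8 (1S,4R,5R)-4-iodo-7-oxo-6-oxabicyclo[3.2.1]octan-1-yl benzoate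
Conditions: I2, KI, NaHCO3, H2O/CH2Cl2, 0 °C to rt, dark
Reagents that add atoms: iodine, II
Why: Iodolactonisation: iodonium formation on C4=C5 is reversible, and only the iodonium on the face opposite the carboxylate can be opened intramolecularly, attack at C5 (γ-lactone) being kinetically preferred over attack at C4 (δ-lactone). O5 is therefore delivered cis to the carboxyl group and iodine ends up trans to it at C4, both centres being set by C1.

Step 6
Reactants: 8 (1S,4R,5R)-4-iodo-7-oxo-6-oxabicyclo[3.2.1]octan-1-yl benzoate
Product: 9 (1S,5R)-7-oxo-6-oxabicyclo[3.2.1]oct-3-en-1-yl benzoate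
Conditions: DBU, toluene, 80 °C
Reagents that add atoms: none
Why: E2 elimination: the axial C4–I bond is anti-periplanar only to the axial hydrogen at C3 (at C5 the axial position is taken by the lactone oxygen), so the alkene forms at C3=C4 and C1 and C5 are untouched.

Step 7
Reactants: 9 (1S,5R)-7-oxo-6-oxabicyclo[3.2.1]oct-3-en-1-yl benzoate
Product: 10 (1S,3R,4R,5R)-3,4-dihydroxy-7-oxo-6-oxabicyclo[3.2.1]octan-1-yl benzoate (1-O-benzoylquinide)
Conditions: OsO4 (2 mol %), NMO, acetone/H2O, rt
Reagents that add atoms: osmium tetroxide, O=[Os](=O)(=O)=O; N-methylmorpholine N-oxide, C[N+]1([O-])CCOCC1; water, O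
Why: Catalytic syn-dihydroxylation ([3+2] addition of OsO4 with NMO as reoxidant): the lactone bridge covers the upper face of C3=C4, so the osmate ester forms on the lower (exo) face. Both new hydroxyls end up cis to each other and trans to O5, the quinide arrangement, so C3 and C4 are set by the bicyclic framework.

Step 8
Reactants: 10 1-O-benzoylquinide
Product: 12 (1S,3R,4R,5R)-4-hydroxy-3-[(4-methoxybenzyl)oxy]-7-oxo-6-oxabicyclo[3.2.1]octan-1-yl benzoate, via dibutylstannylene acetal 11 (not isolated)
Conditions: Bu2SnO, toluene, reflux (Dean–Stark); then 4-methoxybenzyl chloride, Bu4NI, 80 °C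
Reagents that add atoms: 4-methoxybenzyl chloride, COc1ccc(CCl)cc1
Why: Regioselective O-alkylation through a dibutylstannylene acetal: in the stannylene of a cis-1,2-diol on a six-membered ring the equatorial oxygen is the more nucleophilic one, and in 10 O3 is equatorial while O4 is axial, so iodide-assisted alkylation should go to O3. The conditions are neutral, so the lactone and the tertiary benzoate persist; no stereocentre is formed.

Step 9
Reactants: 12 1-O-benzoyl-3-O-(4-methoxybenzyl)quinide
Product: 13 3-O-(4-methoxybenzyl)quinic acid
Conditions: LiOH·H2O, THF/H2O, 0 °C to rt; then 1 M HCl to pH 3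
Reagents that add atoms: lithium hydroxide, [Li+].[OH-]
Why: Saponification: hydroxide opens the bridged γ-lactone by acyl–oxygen cleavage and cleaves the tertiary benzoate, both made irreversible by carboxylate formation. No C–O bond at a stereocentre is broken, and the benzyl ether is inert and cannot migrate.

Step 10
Reactants: 13 3-O-(4-methoxybenzyl)quinic acid
Product: 14 4-methoxybenzyl 3-O-(4-methoxybenzyl)quinate
Conditions: Cs2CO3, 4-methoxybenzyl chloride, DMF, rt
Reagents that add atoms: 4-methoxybenzyl chloride, COc1ccc(CCl)cc1
Why: SN2 O-alkylation of the caesium carboxylate: under carbonate in DMF the carboxylate is the only anion present, so the three hydroxyls are not alkylated. The ester prevents relactonisation onto O5 in the next step.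

Step 11
Reactants: 15 (E)-4-acetoxycinnamic acid
Product: 16 (E)-4-acetoxycinnamoyl chloride
Conditions: (COCl)2, DMF (cat.), CH2Cl2, 0 °C to rt; evaporate
Reagents that add atoms: oxalyl chloride, O=C(Cl)C(=O)Cl
Why: Acid chloride formation through the chloroiminium species from DMF and oxalyl chloride; the aryl acetate and the E-alkene are unaffected.

Step 12
Reactants: 14 4-methoxybenzyl 3-O-(4-methoxybenzyl)quinate; 16 (E)-4-acetoxycinnamoyl chloride
Product: 17 4-methoxybenzyl 4,5-bis-O-[(E)-4-acetoxycinnamoyl]-3-O-(4-methoxybenzyl)quinate
Conditions: 16 (3 equiv), pyridine, DMAP (0.3 equiv), CH2Cl2, 0 °C to rt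
Reagents that add atoms: none
Why: DMAP-catalysed acylation via the N-acylpyridinium ion: the two equatorial secondary hydroxyls at C4 and C5 are esterified, while the tertiary O1 next to the ester group is too hindered to react at room temperature. With O3 etherified, no acyl migration is possible.

Step 13
Reactants: 17 4-methoxybenzyl 4,5-bis-O-[(E)-4-acetoxycinnamoyl]-3-O-(4-methoxybenzyl)quinate
Product: 18 4,5-bis-O-[(E)-4-acetoxycinnamoyl]quinic acid
Conditions: TFA/CH2Cl2 (1:4), anisole, 0 °C to rt
Reagents that add atoms: none
Why: SN1-type acidolysis of the 4-methoxybenzyl ether and ester: protonation and loss of the stabilised benzyl cation, which anisole traps by Friedel–Crafts alkylation. Cinnamoyl and aryl acetate esters are stable to anhydrous acid, and the acetylated phenol rings are too electron-poor to compete with anisole for the cation.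

Step 14
Reactants: 18 4,5-bis-O-[(E)-4-acetoxycinnamoyl]quinic acid
Product: 19 target
Conditions: 2 M aq. HCl/THF (1:2), rt
Reagents that add atoms: none
Why: Acid-catalysed ester hydrolysis: the unhindered, non-conjugated phenolic acetates should hydrolyse much faster than the conjugated cinnamates of hindered secondary alcohols. Under acid the O4-to-O3 acyl migration that base would trigger is slow.

## Compound list

1 | 2,2-dimethyl-1,3-dioxan-5-one | CC1(C)OCC(=O)CO1 | starting material
2 | benzoyl chloride | O=C(Cl)c1ccccc1 | starting material
3 | 2,2-dimethyl-4H-1,3-dioxin-5-yl benzoate | CC1(C)OCC(OC(=O)c2ccccc2)=CO1 | intermediate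
4 | 2-(benzoyloxy)prop-2-enal | C=C(C=O)OC(=O)c1ccccc1 | intermediate
5 | buta-1,3-diene | C=CC=C | starting material
6 | (S)-1-formylcyclohex-3-en-1-yl benzoate | O=C[C@]1(OC(=O)c2ccccc2)CCC=CC1 | intermediate
7 | (S)-1-(benzoyloxy)cyclohex-3-ene-1-carboxylic acid | O=C(O)[C@]1(OC(=O)c2ccccc2)CCC=CC1 | intermediate
8 | (1S,4R,5R)-4-iodo-7-oxo-6-oxabicyclo[3.2.1]octan-1-yl benzoate (iodine trans to the lactone oxygen) | O=C1O[C@@H]2C[C@@]1(OC(=O)c3ccccc3)CC[C@H]2I | intermediate
9 | (1S,5R)-7-oxo-6-oxabicyclo[3.2.1]oct-3-en-1-yl benzoate | O=C1O[C@@H]2C[C@@]1(OC(=O)c3ccccc3)CC=C2 | intermediate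
10 | (1S,3R,4R,5R)-3,4-dihydroxy-7-oxo-6-oxabicyclo[3.2.1]octan-1-yl benzoate (1-O-benzoylquinide) | O=C1O[C@@H]2C[C@@]1(OC(=O)c3ccccc3)C[C@@H](O)[C@H]2O | intermediate
11 | 3,4-O-dibutylstannylene acetal of 1-O-benzoylquinide | O=C1O[C@@H]2C[C@@]1(OC(=O)c3ccccc3)C[C@H]3O[Sn](CCCC)(CCCC)O[C@@H]23 | intermediate
12 | (1S,3R,4R,5R)-4-hydroxy-3-[(4-methoxybenzyl)oxy]-7-oxo-6-oxabicyclo[3.2.1]octan-1-yl benzoate (1-O-benzoyl-3-O-(4-methoxybenzyl)quinide) | O=C1O[C@@H]2C[C@@]1(OC(=O)c3ccccc3)C[C@@H](OCc3ccc(OC)cc3)[C@H]2O | intermediate
13 | 3-O-(4-methoxybenzyl)quinic acid | O[C@@H]1[C@H](OCc2ccc(OC)cc2)C[C@@](O)(C(=O)O)C[C@H]1O | intermediate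
14 | 4-methoxybenzyl 3-O-(4-methoxybenzyl)quinate | O[C@@H]1[C@H](OCc2ccc(OC)cc2)C[C@@](O)(C(=O)OCc2ccc(OC)cc2)C[C@H]1O | intermediate
15 | (E)-4-acetoxycinnamic acid | CC(=O)Oc1ccc(/C=C/C(=O)O)cc1 | starting material
16 | (E)-4-acetoxycinnamoyl chloride | CC(=O)Oc1ccc(/C=C/C(=O)Cl)cc1 | intermediate
17 | 4-methoxybenzyl 4,5-bis-O-[(E)-4-acetoxycinnamoyl]-3-O-(4-methoxybenzyl)quinate | O=C(/C=C/c1ccc(OC(C)=O)cc1)O[C@@H]1[C@H](OCc2ccc(OC)cc2)C[C@@](O)(C(=O)OCc2ccc(OC)cc2)C[C@H]1OC(=O)/C=C/c1ccc(OC(C)=O)cc1 | intermediate
18 | 4,5-bis-O-[(E)-4-acetoxycinnamoyl]quinic acid | O=C(/C=C/c1ccc(OC(C)=O)cc1)O[C@@H]1[C@H](O)C[C@@](O)(C(=O)O)C[C@H]1OC(=O)/C=C/c1ccc(OC(C)=O)cc1 | intermediate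
19 | target | O=C(/C=C/c1ccc(O)cc1)O[C@@H]1[C@H](O)C[C@@](O)(C(=O)O)C[C@H]1OC(=O)/C=C/c1ccc(O)cc1 | target

## Step count and least certain steps

Total: 14 steps. Longest linear sequence: 13 steps (steps 1–10 and 12–14, from 1 to 19); step 11 is a one-step side branch.

**Step 3 (key step).** The most likely failure is slow cycloaddition of the unactivated diene, so that polymerisation of 4 and the uncatalysed background reaction compete and lower both conversion and enantiomeric purity; warming to force conversion would erode the facial selectivity further. The fallback sets out from 4 and 5 and returns at 7. Uncatalysed cycloaddition in toluene at 110 °C in a sealed vessel would give racemic 1-formylcyclohex-3-en-1-yl benzoate F1. Oxidation as in step 4 would give racemic 1-(benzoyloxy)cyclohex-3-ene-1-carboxylic acid F2. Crystallisation of its salt with 1-phenylethylamine, used as whichever enantiomer forms the less soluble salt with the (S)-acid, would give 1-phenylethylammonium (S)-1-(benzoyloxy)cyclohex-3-ene-1-carboxylate F3, and acidification releases 7.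

**Step 8.** The risk is regiochemical leakage in the alkylation of the stannylene (reaction through O4 or double alkylation), or tin-promoted acyl transfer at the temperature the benzyl chloride needs. The fallback sets out from 10 and returns at 13, and fixes the regiochemistry by a different principle. Trimethyl orthobenzoate with CSA (cat.) would give the cyclic 3,4-O-(α-methoxybenzylidene) orthoester of 1-O-benzoylquinide F4. Mild aqueous acetic acid opens such orthoesters of cis-diols to the axial ester, here 1,4-di-O-benzoylquinide F5 with the equatorial O3 free. 4-Methoxybenzyl trichloroacetimidate with CSA (cat.) would then give 1,4-di-O-benzoyl-3-O-(4-methoxybenzyl)quinide F6, and the saponification of step 9 removes both benzoates and opens the lactone to 13.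

**Step 12.** The risks are incomplete acylation of O4, which is flanked by the axial O3 ether and the new O5 ester; over-acylation of the tertiary O1 when excess reagent is used to push the reaction; and DMAP-mediated acetyl transfer from the aryl acetates. The fallback sets out from 14 and returns at 19; it builds the cinnamoyl units on the ring instead of transferring them. Meldrum's acid in toluene at 90 °C would give 4-methoxybenzyl 4,5-bis-O-(carboxyacetyl)-3-O-(4-methoxybenzyl)quinate F7. Knoevenagel–Doebner condensation with 4-hydroxybenzaldehyde (pyridine, piperidine cat.) would give 4-methoxybenzyl 4,5-di-O-[(E)-4-hydroxycinnamoyl]-3-O-(4-methoxybenzyl)quinate F8 with decarboxylation; O3 is still blocked, so the basic medium cannot cause migration. TFA with a large excess of anisole, otherwise as in step 13, then gives 19.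

**Step 14.** The risk is that acetate hydrolysis is slow enough for partial cleavage of the cinnamoyl esters, or acid-promoted drift of the O4 acyl group to the now free O3, to compete over the long reaction time. The fallback sets out from 14 and returns at 19; it removes the need for any aqueous hydrolysis. (E)-4-tert-Butoxycinnamic acid F9 (from commercial 4-tert-butoxybenzaldehyde and malonic acid, pyridine/piperidine) would be coupled to 14 under Yamaguchi conditions (2,4,6-trichlorobenzoyl chloride, Et3N, DMAP) to give 4-methoxybenzyl 4,5-bis-O-[(E)-4-tert-butoxycinnamoyl]-3-O-(4-methoxybenzyl)quinate F10. A single TFA/anisole treatment would cleave the aryl tert-butyl ethers together with both 4-methoxybenzyl groups and give 19.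

## Further compounds

F1 | step 3 | racemic 1-formylcyclohex-3-en-1-yl benzoate | O=CC1(OC(=O)c2ccccc2)CCC=CC1
F2 | step 3 | racemic 1-(benzoyloxy)cyclohex-3-ene-1-carboxylic acid | O=C(O)C1(OC(=O)c2ccccc2)CCC=CC1
F3 | step 3 | 1-phenylethylammonium (S)-1-(benzoyloxy)cyclohex-3-ene-1-carboxylate (one enantiomer of the amine, drawn without its configuration) | [O-]C(=O)[C@]1(OC(=O)c2ccccc2)CCC=CC1.CC(c1ccccc1)[NH3+]
F4 | step 8 | 3,4-O-(α-methoxybenzylidene) orthoester of 1-O-benzoylquinide (mixture at the orthoester carbon) | O=C1O[C@@H]2C[C@@]1(OC(=O)c3ccccc3)C[C@H]3OC(OC)(c4ccccc4)O[C@@H]23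
F5 | step 8 | 1,4-di-O-benzoylquinide | O=C1O[C@@H]2C[C@@]1(OC(=O)c3ccccc3)C[C@@H](O)[C@H]2OC(=O)c4ccccc4
F6 | step 8 | 1,4-di-O-benzoyl-3-O-(4-methoxybenzyl)quinide | O=C1O[C@@H]2C[C@@]1(OC(=O)c3ccccc3)C[C@@H](OCc3ccc(OC)cc3)[C@H]2OC(=O)c4ccccc4
F7 | step 12 | 4-methoxybenzyl 4,5-bis-O-(carboxyacetyl)-3-O-(4-methoxybenzyl)quinate | OC(=O)CC(=O)O[C@@H]1[C@H](OCc2ccc(OC)cc2)C[C@@](O)(C(=O)OCc2ccc(OC)cc2)C[C@H]1OC(=O)CC(=O)O
F8 | step 12 | 4-methoxybenzyl 4,5-di-O-[(E)-4-hydroxycinnamoyl]-3-O-(4-methoxybenzyl)quinate | O=C(/C=C/c1ccc(O)cc1)O[C@@H]1[C@H](OCc2ccc(OC)cc2)C[C@@](O)(C(=O)OCc2ccc(OC)cc2)C[C@H]1OC(=O)/C=C/c1ccc(O)cc1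
F9 | step 14 | (E)-4-tert-butoxycinnamic acid | CC(C)(C)Oc1ccc(/C=C/C(=O)O)cc1
F10 | step 14 | 4-methoxybenzyl 4,5-bis-O-[(E)-4-tert-butoxycinnamoyl]-3-O-(4-methoxybenzyl)quinate | O=C(/C=C/c1ccc(OC(C)(C)C)cc1)O[C@@H]1[C@H](OCc2ccc(OC)cc2)C[C@@](O)(C(=O)OCc2ccc(OC)cc2)C[C@H]1OC(=O)/C=C/c1ccc(OC(C)(C)C)cc1
A1 | alternative 1 | (−)-shikimic acid | O[C@@H]1[C@H](O)C=C(C(=O)O)C[C@H]1O
A2 | alternative 1 | allyl 4,5-bis-O-[(E)-4-acetoxycinnamoyl]shikimate | O=C(/C=C/c1ccc(OC(C)=O)cc1)O[C@@H]1[C@H](O)C=C(C(=O)OCC=C)C[C@H]1OC(=O)/C=C/c1ccc(OC(C)=O)cc1
A3 | alternative 1 | allyl 1,2-anhydro-4,5-bis-O-[(E)-4-acetoxycinnamoyl]-2-hydroxyquinate (1,2-epoxide cis to O3) | O=C(/C=C/c1ccc(OC(C)=O)cc1)O[C@@H]1[C@H](O)[C@@H]2O[C@]2(C(=O)OCC=C)C[C@H]1OC(=O)/C=C/c1ccc(OC(C)=O)cc1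
A4 | alternative 2 | pivalaldehyde dioxolanone of 3-O-(tert-butyldimethylsilyl)-4,5-didehydro-4,5-dideoxyquinic acid | C1[C@H](O[Si](C)(C)C(C)(C)C)C[C@]2(O[C@@H](C(C)(C)C)OC2=O)CC=1
A5 | alternative 2 | silver (E)-4-acetoxycinnamate | CC(=O)Oc1ccc(/C=C/C(=O)[O-])cc1.[Ag+]
A6 | alternative 2 | 4,5-bis-O-[(E)-4-acetoxycinnamoyl]-3-O-(tert-butyldimethylsilyl)quinic acid pivalaldehyde dioxolanone | O=C(/C=C/c1ccc(OC(C)=O)cc1)O[C@@H]1[C@H](O[Si](C)(C)C(C)(C)C)C[C@]2(O[C@@H](C(C)(C)C)OC2=O)C[C@H]1OC(=O)/C=C/c1ccc(OC(C)=O)cc1
A7 | alternative 3 | (S)-malic acid | O[C@@H](CC(=O)O)C(=O)O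
A8 | alternative 3 | (3S,5R)-3-allyl-3-hydroxy-5-vinyldihydrofuran-2(3H)-one (allyl and vinyl cis) | C=CC[C@@]1(O)C(=O)O[C@@H](C=C)C1
A9 | alternative 3 | (1S,5R)-1-hydroxy-6-oxabicyclo[3.2.1]oct-3-en-7-one | C1=CC[C@@]2(O)C(=O)O[C@@H]1C2
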